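Labels: C1 is the tertiary-alcohol carbon carrying the C7 benzoyloxymethyl arm, C2 and C6 are its CHOH neighbours, C5 is the CHOBz carbon beside C6, and C3 and C4 are the methylenes. Cutting C2–C3 and C5–C6 leaves O2–C2–C1–C6–O6, a dihydroxyacetone unit whose cis oxygens O2 and O6 fit one benzylidene acetal, and C3–C4–C5, which is acrolein. A chiral pyrrolidine joins purchased 2-phenyl-1,3-dioxan-5-one and acrolein by Michael addition and aldol closure in one flask. This delivers the carbocycle, both C–C bonds and the C2, C5 and C6 stereocentres as a 2,4-dioxabicyclo[3.3.1]nonan-9-one. Ylide epoxidation, benzoate opening and hydrogenolysis complete C1 and C7.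

Key step: step 1

Assumption on the sense of induction: in additions of six-ring ketone enamines, an (S)-pyrrolidine with an acidic side group makes the (S)-α-centre. C2 is (R), so the (R)-catalyst is drawn; its antipode is equally available if the sense proves reversed.
Assumption on the ketone: 1 hydrates easily and is used as the dry monomer (azeotroped with toluene).
Design remark: the monosubstituted benzylidene acetal is kept on purpose. Its equatorial phenyl locks the dioxane chair, and only its hydrogen points toward C4 in the bicycle, whereas a 2,2-dialkyl ketal would push an alkyl group into the C4 methylene. It also leaves by neutral hydrogenolysis beside two benzoates.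

Step 1
Reactants: 1 2-phenyl-1,3-dioxan-5-one; 2 acrolein
Product: 4 (1R,3S,5S,6R)-6-hydroxy-3-phenyl-2,4-dioxabicyclo[3.3.1]nonan-9-one, via keto aldehyde 3 (not isolated)
Conditions: (R)-5-(pyrrolidin-2-yl)-1H-tetrazole (20 mol %), H2O (2 equiv), MeCN, 0 °C; freshly distilled 2 (1 equiv) added by syringe pump to 1 (2 equiv), then 4 °C
Reagents that add atoms: acrolein 2, C=CC=O
Why: Proposed new method: the pyrrolidine nitrogen condenses with 1 to an enamine that adds to the β-carbon of 2 (C2–C3) while the tetrazole N–H holds the acrolein oxygen, the keto aldehyde 3 is taken up again as the enamine toward the still unsubstituted α'-carbon, and this attacks the tethered formyl group (C5–C6) before hydrolysis releases 4 and the amine. The closest known reaction types are the α,α'-annulation of cyclic-ketone enamines with enals or unsaturated keto esters to bicyclo[3.3.1]nonan-9-ones and the proline-type aldol and Michael reactions of 1,3-dioxan-5-ones, but the enantioselective union of this pair has not been shown. The one new ring, the carbocycle, closes by a 6-(enolendo)-exo-trig aldol (both enamine carbons, C6 and C1, end up inside it), which is geometrically open only when the oxopropyl chain stands axial on the dioxane chair. C2 is set by the catalyst, whose preferred enamine face coincides with the stereoelectronically required axial trajectory at only one of the two enantiotopic α-carbons of the phenyl-locked chair, and the same choice makes the acetal carbon stereogenic with phenyl equatorial; C6 is set by the tether, because a three-carbon bridge can span only cis-diaxial positions (this overrides the catalyst's own facial preference in the second enamine, which may slow the closure but cannot misdirect it); C5 is set by the hydrogen bond from the tetrazole to the formyl oxygen, which keeps O5 gauche to C1 and hence axial on the new chair, trans to O6. The step needs conjugate rather than carbonyl addition to 2, one annulation rather than double alkylation, and no further reaction of the product: 1,2-addition is reversible while the Michael–aldol sequence is a sink, slow addition of 2 lets the intramolecular aldol outrun a second Michael addition, 1 offers only C2 and C6 as nucleophilic carbons, and 4 has only bridgehead α-carbons and can form no further enamine.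

Step 2
Reactants: 4 bicyclic hydroxy ketone; 5 benzoyl chloride
Product: 6 (1R,3S,5S,6R)-9-oxo-3-phenyl-2,4-dioxabicyclo[3.3.1]nonan-6-yl benzoate
Conditions: BzCl (1.5 equiv), pyridine, DMAP (cat.), CH2Cl2, 0 °C to rt
Reagents that add atoms: benzoyl chloride 5, O=C(Cl)c1ccccc1
Why: DMAP-catalysed O-acylation (nucleophilic acyl substitution) leaves the C5–O bond intact and so retains C5, installs the first benzoate of the target, and caps the aldol hydroxyl so that retro-aldol cleavage is no longer possible in the basic step that follows.

Step 3
Reactants: 6 keto benzoate; 7 trimethylsulfonium iodide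
Product: 8 (1R,3S,5S,6R,9S)-3-phenylspiro[2,4-dioxabicyclo[3.3.1]nonane-9,2'-oxiran]-6-yl benzoate
Conditions: Me3SI (1.5 equiv), KN(SiMe3)2 (1.3 equiv), THF, −20 °C (ylide pre-formed); then 6 (dried azeotropically), −20 to 0 °C
Reagents that add atoms: trimethylsulfonium iodide 7, C[S+](C)C.[I-] (delivers the CH2 that becomes C7)
Why: Corey–Chaykovsky epoxidation, in which the unstabilised ylide should add irreversibly to the strongly electrophilic, non-enolisable α,α'-dioxygenated bridge ketone faster than to the benzoate (β-elimination is excluded because bridgehead enolisation is geometrically forbidden), and should approach over the dioxane ring, where only oxygen lone pairs flank the path, because the other face is screened by the axial C5 benzoate and the axial C3–H, so that C7 ends cis to O2 and O6, O1 ends trans to them, and C1 is set as (S).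

Step 4
Reactants: 8 spiro-epoxide; 9 benzoic acid
Product: 10 [(1R,3S,5S,6R,9S)-6-(benzoyloxy)-9-hydroxy-3-phenyl-2,4-dioxabicyclo[3.3.1]nonan-9-yl]methyl benzoate
Conditions: PhCO2H (2 equiv), Bu4N(O2CPh) (10 mol %), MeCN, 70 °C
Reagents that add atoms: benzoic acid 9, O=C(O)c1ccccc1
Why: Buffered SN2 opening of a 2,2-disubstituted epoxide by carboxylate at its unsubstituted carbon C7 leaves the C1–O bond, and hence the C1 configuration, untouched; ionisation at C1 is disfavoured by the adjacent C–O bonds at C2, C6 and C7, and the excess acid protonates the tertiary alkoxide at once, which suppresses benzoyl migration.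

Step 5
Reactants: 10 dibenzoate acetal
Product: 11 [(1S,2R,5R,6S)-5-(benzoyloxy)-1,2,6-trihydroxycyclohexyl]methyl benzoate (target CNP0264996.1)
Conditions: H2 (1 atm), Pd(OH)2/C, EtOAc–EtOH, rt
Reagents that add atoms: none
Why: Catalytic hydrogenolysis cleaves the two benzylic C–O bonds of the benzylidene acetal and frees O2–H and O6–H, while the alkyl benzoates have no benzylic C–O bond and the neutral medium prevents acyl migration among the three hydroxyls, so no stereocentre is touched.

Compound list
1 | 2-phenyl-1,3-dioxan-5-one | O=C1COC(c2ccccc2)OC1 | starting material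
2 | acrolein (prop-2-enal) | C=CC=O | starting material
3 | 3-[(2R,4R)-5-oxo-2-phenyl-1,3-dioxan-4-yl]propanal (trans: phenyl equatorial, oxopropyl chain axial) | O=C1[C@@H](CCC=O)O[C@H](c2ccccc2)OC1 | intermediate (not isolated)
4 | (1R,3S,5S,6R)-6-hydroxy-3-phenyl-2,4-dioxabicyclo[3.3.1]nonan-9-one (phenyl equatorial on the dioxane ring; hydroxyl axial on the carbocycle, trans to the neighbouring acetal oxygen; bicycle C1, C5, C6, C9 = C2, C6, C5, C1 of the target) | O=C1[C@@H]2O[C@H](c3ccccc3)O[C@H]1[C@H](O)CC2 | intermediate
5 | benzoyl chloride | O=C(Cl)c1ccccc1 | starting material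
6 | (1R,3S,5S,6R)-9-oxo-3-phenyl-2,4-dioxabicyclo[3.3.1]nonan-6-yl benzoate | O=C1[C@@H]2O[C@H](c3ccccc3)O[C@H]1[C@H](OC(=O)c4ccccc4)CC2 | intermediate
7 | trimethylsulfonium iodide | C[S+](C)C.[I-] | starting material
8 | (1R,3S,5S,6R,9S)-3-phenylspiro[2,4-dioxabicyclo[3.3.1]nonane-9,2'-oxiran]-6-yl benzoate (epoxide CH2 over the dioxane ring, epoxide O over the carbocycle) | C1O[C@]12[C@@H]3O[C@H](c4ccccc4)O[C@H]2[C@H](OC(=O)c5ccccc5)CC3 | intermediate
9 | benzoic acid | O=C(O)c1ccccc1 | starting material
10 | [(1R,3S,5S,6R,9S)-6-(benzoyloxy)-9-hydroxy-3-phenyl-2,4-dioxabicyclo[3.3.1]nonan-9-yl]methyl benzoate | O[C@@]1(COC(=O)c5ccccc5)[C@@H]2O[C@H](c3ccccc3)O[C@H]1[C@H](OC(=O)c4ccccc4)CC2 | intermediate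
11 | [(1S,2R,5R,6S)-5-(benzoyloxy)-1,2,6-trihydroxycyclohexyl]methyl benzoate (labels of this route; C7, O2 and O6 on one ring face, O1 and O5 on the other) | O=C(OC[C@]1(O)[C@H](O)CC[C@@H](OC(=O)c2ccccc2)[C@@H]1O)c1ccccc1 | target

Total step count: 5. Longest linear sequence: 5 (1 to 11).

Steps most likely to fail

Step 1. Several processes may undermine it:
- amine-initiated polymerisation of acrolein
- self-aldolisation of the unhindered ketone
- capture of the catalyst by a Mannich-type closure
- weak discrimination between the two enantiotopic α-carbons
- aldol closure with O5 equatorial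

The fallback splits the annulation into known reactions and sets out from 1.

Enantioselective deprotonation uses C₂-symmetric lithium bis(1-phenylethyl)amide (the enantiomer leading to F1 being chosen by a test run) and LiCl in THF at −95 °C with Me3SiCl present. This desymmetrisation is known for 2-substituted 1,3-dioxan-5-ones. It should give the silyl enol ether trimethyl{[(2R)-2-phenyl-4H-1,3-dioxin-5-yl]oxy}silane F1, in which the choice of α-carbon is already stored at the acetal carbon.

Mukaiyama–Michael addition of F1 to 2 under iminium activation (morpholinium trifluoroacetate, moist CH2Cl2, −20 °C) should give 3. Beside it would form its C2 epimer, 3-[(2R,4S)-5-oxo-2-phenyl-1,3-dioxan-4-yl]propanal F2. The two interconvert by enolisation and only 3 can close. Catalytic pyrrolidinium acetate therefore funnels both through the intramolecular aldol to 4, where the route is rejoined.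

Material that closes with O5 equatorial is the C5 epimer (1R,3S,5S,6S)-6-hydroxy-3-phenyl-2,4-dioxabicyclo[3.3.1]nonan-9-one F3. It returns at 6 by Mitsunobu benzoylation with 9, PPh3 and DIAD. This proceeds with inversion, and elimination is excluded at the bridgehead. The same exit serves any F3 formed in step 1 itself.

Step 3. The ylide may attack the C5 benzoate, benzoyl may transfer to the nascent C1 alkoxide that sits 1,3-diaxial to it, or the facial bias may be insufficient. The fallback replaces epoxidation by nucleophilic hydroxymethylation and sets out from 6.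

- Addition of (i-PrO)Me2SiCH2MgCl in THF at −78 °C, with a cold quench, should take the same open face. It gives the carbinol 9-{[dimethyl(propan-2-yloxy)silyl]methyl}-9-hydroxy-3-phenyl-2,4-dioxabicyclo[3.3.1]nonan-6-yl benzoate F4.
- Tamao–Fleming oxidation (H2O2, KF, KHCO3, THF–MeOH) gives the diol 9-hydroxy-9-(hydroxymethyl)-3-phenyl-2,4-dioxabicyclo[3.3.1]nonan-6-yl benzoate F5.
- Benzoylation of the primary hydroxyl alone (5, pyridine, CH2Cl2, −20 °C) returns to the route at 10 and bypasses 8.

Methylenation followed by epoxidation or dihydroxylation is deliberately not used. An oxidant would take the same open face and place O1, not C7, over the dioxane ring.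

Step 4. Substitution at C7 may be slow because the anionic nucleophile must pass the lone pairs of O2 and O6, and benzoyl migration to O1 may set in at the temperature then needed. The fallback accepts ester loss and sets out from 8.

- KOH in DMSO–H2O at 80 °C should open the epoxide at C7 with hydroxide and saponify the C5 ester. This gives the triol 9-(hydroxymethyl)-3-phenyl-2,4-dioxabicyclo[3.3.1]nonane-6,9-diol F6. O5 cannot interfere because it lies on the ring face opposite to C7.
- Benzoylation with 5 (2.3 equiv), pyridine and catalytic DMAP at 0 °C acylates the primary O7 and the secondary O5, while the tertiary O1 stays free. This returns to the route at 10.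

Further compounds
F1 | step 1 | trimethyl{[(2R)-2-phenyl-4H-1,3-dioxin-5-yl]oxy}silane | C[Si](C)(C)OC1=CO[C@H](c2ccccc2)OC1
F2 | step 1 | 3-[(2R,4S)-5-oxo-2-phenyl-1,3-dioxan-4-yl]propanal (cis, chain equatorial) | O=C1[C@H](CCC=O)O[C@H](c2ccccc2)OC1
F3 | step 1 | (1R,3S,5S,6S)-6-hydroxy-3-phenyl-2,4-dioxabicyclo[3.3.1]nonan-9-one (hydroxyl equatorial, cis to O6) | O=C1[C@@H]2O[C@H](c3ccccc3)O[C@H]1[C@@H](O)CC2
F4 | step 3 | 9-{[dimethyl(propan-2-yloxy)silyl]methyl}-9-hydroxy-3-phenyl-2,4-dioxabicyclo[3.3.1]nonan-6-yl benzoate (silylmethyl over the dioxane ring) | O[C@@]1(C[Si](C)(C)OC(C)C)[C@@H]2O[C@H](c3ccccc3)O[C@H]1[C@H](OC(=O)c4ccccc4)CC2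
F5 | step 3 | 9-hydroxy-9-(hydroxymethyl)-3-phenyl-2,4-dioxabicyclo[3.3.1]nonan-6-yl benzoate | O[C@@]1(CO)[C@@H]2O[C@H](c3ccccc3)O[C@H]1[C@H](OC(=O)c4ccccc4)CC2
F6 | step 4 | 9-(hydroxymethyl)-3-phenyl-2,4-dioxabicyclo[3.3.1]nonane-6,9-diol | O[C@@]1(CO)[C@@H]2O[C@H](c3ccccc3)O[C@H]1[C@H](O)CC2
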